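## Retrosynthetic overview

1. Target ⇐ N‑PMB removal (CAN) ⇐ β,γ‑enone from fluoride desilylation ⇐ aldol of the C12 aldehyde with an N‑PMB‑succinimide enolate. The aldol forms C12–C13 and sets C12/C13. The C8 methylene comes from a β‑silylmethyl enone made by Negishi coupling of a β‑chloroenone.
2. C2–Cl ⇐ SN2 inversion of a 2β‑alcohol ⇐ K‑Selectride reduction of a 2‑keto‑dione. That trione comes from acid‑promoted cyclization and hydrolysis of a bis(enol ether) diene, which forms the C4–C5 bond and fixes C5 and C9 thermodynamically.
3. The diene ⇐ Wittig of a quaternary aldehyde ⇐ asymmetric Birch reductive methylation of 2‑allyl‑3,5‑dimethoxybenzamide. This dearomatization creates ring B and the C10 quaternary stereocentre, starting from cheap 3,5‑dimethoxybenzoic acid.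
4. Ring order: ring B (Birch dearomatization), then ring A (cationic closure). The succinimide is pre‑formed and attached last by aldol.

**Assumptions (one line):** the (S)‑prolinol‑derived auxiliary gives the C10 sense drawn (otherwise use the (R)‑auxiliary); C5 and C9 equilibrate to the trans‑fused, equatorial‑side‑chain isomer; the less hindered C8 carbonyl of the dione reacts selectively; the C12/C13 aldol diastereomers are separable.

## Route

**Step 1**
Reactants: 1 (3,5‑dimethoxybenzoic acid), 2 ((S)‑2‑(methoxymethyl)pyrrolidine)
Product: 3, the (S)‑SMP amide of 1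
Conditions: (i) (COCl)2, cat. DMF, CH2Cl2, rt; (ii) 2, Et3N, CH2Cl2, 0 °C
Reagents that add atoms: none (2 is reactant)
Why: Acid chloride amidation installs the chiral auxiliary that will direct the Birch alkylation.

**Step 2**
Reactants: 3, 4 (allyl bromide)
Product: 5, the 2‑allyl amide
Conditions: s‑BuLi, TMEDA, THF, –78 °C; then cat. CuI, 4
Reagents that add atoms: allyl bromide, C=CCBr
Why: Directed ortho‑metalation at C2, which is flanked by the amide and a methoxy group, followed by allylation. This installs the future C9–C11–C12 unit and the ortho substituent that the Schultz chelation model requires.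

**Step 3 (key dearomatization)**
Reactants: 5, 6 (iodomethane)
Product: 7, the 1‑methyl‑3,5‑dimethoxycyclohexa‑2,5‑diene quaternary amide
Conditions: Li, NH3(l), THF, t‑BuOH (1.1 equiv), –78 °C; then MeI, –78 °C → rt
Reagents that add atoms: iodomethane, CI
Why: Asymmetric Birch reduction–alkylation (Schultz). The Li‑chelated amide enolate is methylated from one face, which sets C10 and leaves a bis(enol ether) 1,4‑diene that becomes ring B. Para protonation gives C7H2.

**Step 4**
Reactants: 7
Product: 8, the quaternary aldehyde (C1 aldehyde, auxiliary released)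
Conditions: LiAlH(OEt)3, THF, 0 °C → rt; Rochelle workup
Reagents that add atoms: none
Why: Brown partial reduction of the tertiary amide to the aldehyde, which tolerates the enol ethers and the alkene; SMP is recovered.

**Step 5 (parallel reagent preparation)**
Reactants: 9 (prenal), 10 (triphenylphosphine), 11 (methanol)
Product: 12, the α‑methoxyallyl phosphonium tetrafluoroborate
Conditions: HBF4·OEt2, MeOH/CH2Cl2, 0 °C → rt
Reagents that add atoms: HBF4, [H+].F[B-](F)(F)F, and methanol, CO
Why: 1,2‑Addition of PPh3 to the enal with methanol capture gives the α‑alkoxyphosphonium salt, the precursor of the 2‑methoxydiene.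

**Step 6**
Reactants: 8, 12
Product: 13, the 2‑methoxy‑1,3‑diene (C1=C2(OMe)–C3=C4Me2), E/Z mixture
Conditions: KHMDS, THF, 0 °C, then 8, 50 °C
Reagents that add atoms: none beyond 12
Why: Wittig olefination of the non‑enolizable aldehyde. Both alkene geometries converge in the next step.

**Step 7**
Reactants: 13 (via in‑situ 14, the cyclized tri(enol ether), not isolated)
Product: 15, the trione (ring A/B, C2=O, C6=O, C8=O, 5α‑H, 9α‑H)
Conditions: (i) HNTf2 (5 mol%), CH2Cl2, –78 → –30 °C; (ii) then 2 M aq. HCl/THF, 55 °C
Reagents that add atoms: water, O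
Why: Proposed new method: catalytic acid protonates the diene at C1 to give a vinylogous oxocarbenium (protonated enone). The C5 enol‑ether carbon attacks its tertiary terminus C4 in a 6‑endo closure, closest to an enol‑ether‑terminated cation–olefin cyclization or Mukaiyama–Michael. This gives the C5 stereocentre cis to the C10 methyl, together with the C2 enol ether and a 2,4‑dimethoxydiene in ring B. Hot aqueous acid then hydrolyses all three enol ethers to the trione, and enolization equilibrates C5 and C9 to the thermodynamic trans‑fused, C9‑equatorial‑side‑chain isomer.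

**Step 8**
Reactants: 15
Product: 16, the 2β‑hydroxy dione
Conditions: K‑Selectride (3.5 equiv), THF, –78 °C
Reagents that add atoms: none (H only)
Why: The dione is deprotonated to its inert enolate. The bulky hydride then adds to the C2 ketone from the α‑face (equatorial attack), because the β‑face is blocked by the syn‑axial C19/C20 methyls. This gives axial 2β‑OH.

**Step 9**
Reactants: 16, 17 (hexachloroethane), PPh3 (10)
Product: 18, the 2α‑chloro‑β‑chloroenone
Conditions: PPh3 (4 equiv), C2Cl6 (4 equiv), CH2Cl2, 0 → 40 °C
Reagents that add atoms: hexachloroethane, ClC(Cl)(Cl)C(Cl)(Cl)Cl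
Why: Proposed new method: Ph3PCl2, formed in situ, converts the vinylogous acid (dione enol) at the less hindered C8 carbonyl into the β‑chloroenone by addition–elimination. It also converts the axial 2β‑OH into chloride by Appel SN2 with inversion, giving 2α‑Cl. These are two known Ph3P/halogen reactions applied together.

**Step 10**
Reactants: 18, 19 (TMSCH2ZnCl)
Product: 20, the β‑(trimethylsilylmethyl) enone
Conditions: 19 (2.5 equiv), Pd(PPh3)4 (5 mol%), THF, 50 °C
Reagents that add atoms: (trimethylsilyl)methylzinc chloride, C[Si](C)(C)C[Zn]Cl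
Why: Negishi coupling at the vinylogous acid chloride C8 (sp2, no new stereocentre). The unactivated secondary alkyl chloride and the ketone are inert to the organozinc and Pd(0).

**Step 11**
Reactants: 20
Product: 21, the C12 aldehyde
Conditions: OsO4 (5 mol%), NaIO4 (4 equiv), 2,6‑lutidine, dioxane/H2O, rt
Reagents that add atoms: OsO4/NaIO4 as the oxygen source (NaIO4: O=I(=O)(=O)[O-].[Na+])
Why: Lemieux–Johnson cleavage is selective for the unhindered monosubstituted allyl alkene over the electron‑poor, hindered enone alkene. It gives C9–CH2–CHO with no change at C9.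

**Step 12**
Reactants: 21, 22 (N‑PMB‑succinimide)
Product: 23, the aldol adduct (12S,13R isolated)
Conditions: 22 (2.5 equiv), LiHMDS (2.6 equiv), THF, –78 °C; add 21; NH4Cl; HPLC separation of diastereomers
Reagents that add atoms: N‑PMB‑succinimide, O=C1CCC(=O)N1Cc1ccc(OC)cc1
Why: Lithium‑enolate aldol through a Zimmerman–Traxler chair forms C12 and C13. Diastereoselectivity is modest, so the desired (12S,13R) isomer is separated chromatographically.

**Step 13**
Reactants: 23
Product: 24, the PMB‑protected target (exocyclic C8=C17)
Conditions: TBAF (3 equiv), AcOH (3 equiv), THF, 0 °C, 15 min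
Reagents that add atoms: none
Why: Fluoride desilylates the allylsilane to a C6–O⁻/C7=…C8=CH2 dienolate. Kinetic protonation at C7 gives the β,γ‑enone with the exocyclic methylene. AcOH buffering suppresses retro‑aldol and conjugation.

**Step 14**
Reactants: 24
Product: 25, haterumaimide G
Conditions: CAN (4 equiv), NaHCO3, MeCN/H2O 3:1, 0 °C
Reagents that add atoms: none
Why: Oxidative N‑PMB cleavage frees the imide N–H under mild, near‑neutral conditions. The C12, C13 and ring stereocentres are untouched.

## Compound list

| No. | Name | SMILES | Role |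
|---|---|---|---|
| 1 | 3,5‑dimethoxybenzoic acid | COc1cc(OC)cc(C(=O)O)c1 | starting material |
| 2 | (S)‑2‑(methoxymethyl)pyrrolidine | COC[C@@H]1CCCN1 | starting material |
| 3 | (S)‑SMP amide of 1 | COC[C@@H]1CCCN1C(=O)c1cc(OC)cc(OC)c1 | intermediate |
| 4 | allyl bromide | C=CCBr | starting material |
| 5 | 2‑allyl‑3,5‑dimethoxybenzamide (SMP) | COC[C@@H]1CCCN1C(=O)c1cc(OC)cc(OC)c1CC=C | intermediate |
| 6 | iodomethane | CI | starting material |
| 7 | Birch quaternary dienyl amide | COC[C@@H]1CCCN1C(=O)[C@@]2(C)C=C(OC)CC(OC)=C2CC=C | intermediate |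
| 8 | quaternary aldehyde | O=C[C@@]1(C)C=C(OC)CC(OC)=C1CC=C | intermediate |
| 9 | prenal | CC(C)=CC=O | starting material |
| 10 | triphenylphosphine | c1ccccc1P(c1ccccc1)c1ccccc1 | starting material |
| 11 | methanol | CO | starting material |
| 12 | α‑methoxyallyl phosphonium BF4 | COC(C=C(C)C)[P+](c1ccccc1)(c1ccccc1)c1ccccc1.F[B-](F)(F)F | intermediate (reagent) |
| 13 | 2‑methoxydiene | CC(C)=CC(OC)=C[C@@]1(C)C=C(OC)CC(OC)=C1CC=C | intermediate |
| 14 | cyclized tri(enol ether), cis‑fused (in situ) | COC1=CC(C)(C)[C@H]2C(OC)=CC(OC)=C(CC=C)[C@@]2(C)C1 | intermediate |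
| 15 | trione (5α,9α) | O=C1CC(=O)[C@H]2C(C)(C)CC(=O)C[C@]2(C)[C@H]1CC=C | intermediate |
| 16 | 2β‑hydroxy dione | O=C1CC(=O)[C@H]2C(C)(C)C[C@@H](O)C[C@]2(C)[C@H]1CC=C | intermediate |
| 17 | hexachloroethane | ClC(Cl)(Cl)C(Cl)(Cl)Cl | starting material |
| 18 | 2α‑chloro‑β‑chloroenone | ClC1=CC(=O)[C@H]2C(C)(C)C[C@H](Cl)C[C@]2(C)[C@H]1CC=C | intermediate |
| 19 | TMSCH2ZnCl | C[Si](C)(C)C[Zn]Cl | starting material |
| 20 | silylmethyl enone | C[Si](C)(C)CC1=CC(=O)[C@H]2C(C)(C)C[C@H](Cl)C[C@]2(C)[C@H]1CC=C | intermediate |
| 21 | C12 aldehyde | C[Si](C)(C)CC1=CC(=O)[C@H]2C(C)(C)C[C@H](Cl)C[C@]2(C)[C@H]1CC=O | intermediate |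
| 22 | N‑PMB‑succinimide | O=C1CCC(=O)N1Cc1ccc(OC)cc1 | starting material |
| 23 | aldol adduct | C[Si](C)(C)CC1=CC(=O)[C@H]2C(C)(C)C[C@H](Cl)C[C@]2(C)[C@H]1C[C@H](O)[C@H]1CC(=O)N(Cc2ccc(OC)cc2)C1=O | intermediate |
| 24 | PMB‑protected haterumaimide G | C=C1CC(=O)[C@H]2C(C)(C)C[C@H](Cl)C[C@]2(C)[C@H]1C[C@H](O)[C@H]1CC(=O)N(Cc2ccc(OC)cc2)C1=O | intermediate |
| 25 | haterumaimide G | C=C1CC(=O)[C@H]2C(C)(C)C[C@H](Cl)C[C@]2(C)[C@H]1C[C@H](O)[C@H]1CC(=O)NC1=O | target |

**Total steps:** 14 (including the parallel phosphonium salt preparation). **Longest linear sequence:** 13 steps, from 1 to 25.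

## Three steps most likely to fail

1. **Step 7 (cationic cyclization and thermodynamic hydrolysis).** Risks are competing enol‑ether protonation or oligomerization, an incomplete cis→trans C5 equilibration, and the wrong carbonyl being retained at C8 versus C6. Fallback: change the strategy to a Diels–Alder construction of the decalin, using 4,4‑dimethylcyclohexa‑2,5‑dienone (from p‑cresol) and an oxygenated diene under a chiral Lewis acid, then install C10‑Me by enolate methylation.
2. **Step 12 (aldol).** The four C12/C13 diastereomers give a poor yield of the desired isomer, and C13 is epimerizable. Fallback: Wittig of 21 with the commercial N–H phosphorane 3‑(triphenylphosphoranylidene)succinimide, then Weitz–Scheffer epoxidation and SmI2 opening. Alternatively, oxidize the aldol mixture to the β‑keto imide and converge it with Ru‑catalysed dynamic kinetic transfer hydrogenation.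
3. **Step 3 (asymmetric Birch methylation).** Diastereoselectivity for this trisubstituted, meta‑dimethoxy substrate is unproven, and the allyl group could isomerize under the reaction conditions. Fallback: run the reaction on an achiral diethylamide to give racemic 8 and resolve it by preparative chiral HPLC. If that fails, resolve the racemic dione 15 by chiral HPLC instead.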